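The data were generated by integration with made-up constants; noise was put on by code.

At late times the dusk flask stands still: target stays level from 3.00 h to 15.0 h, with a mean reading of 35.0% of the charge.

| setting | dusk | summer | flask |
|---|---|---|---|
| solid substrate | 10 mM | 10 mM | 10 mM |
| temperature | 5 °C | −10 °C | 5 °C |
| remark | the very flask that is asked about, followed so far | run made earlier |  |
| time |  |  | 15 h |

- dusk (time / h: target / %, solid substrate / %): 3.00: 36, 0; 6.00: 33, 2; 10.0: 34, 0; 12.0: 33, 0; 15.0: 39, 1
- summer (time / h: target / %, solid substrate / %): 6.00: 14, 0; 12.0: 13, 1; 20.0: 12, 0; 25.0: 13, 0; 30.0: 16, 2

(scatter of a reading: 1.5 percentage points)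

- epsilon: at 15 h take out 90% of the target then present, then wait 30 h
- theta: change nothing and wait 30 h more
- alpha: at 15 h raise the temperature by 20 K, then wait 30 h

- as a solid, counted per litre of solution: solid substrate
- target taken out counts as made
- at the start none of the solid substrate is in solution

1. target, in percent of the solid substrate first charged, at 15 h
2. which option adds most target ("none" when 2 percentage points or less is all one gets) (epsilon / theta / alpha / none)
3. target present, with what was taken out counted in, in percent of the solid substrate first charged, after epsilon
4. target present, with what was taken out counted in, in percent of the solid substrate first charged, after theta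

In the dusk run the solid substrate reads 0% at the first reading, so 65.0% of the charge sits in something unread. But that remainder does not grow over the dusk run, and the summer flask levels off elsewhere, at a mean of 13.6%. So we read a balance, reached before 3.00 h, well inside the asked time, and reckon with it as a fast step at rest. Dusk gives 0.538, which we carry as the split, target divided by the unseen remainder at late times, the equilibrium constant of that balance.

Theta leaves the split alone, so target stays at 35.0%. Epsilon removes 90% of the target, and the 68.5% still in the flask shares out again at the same split, which makes 55.5% in total. For alpha, summer has a split of 0.157, so the gap between the runs multiplies it by 3.42. But that gap is not the rise, so we take the logarithm of the split as a straight line in inverse absolute temperature, the van 't Hoff line, and reach a split of 2.29 after the rise. That is a gain of 35 percentage points, more than epsilon's 20 points, so we choose alpha.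

The forecast gave 35%, 55.5% and 35% and chose alpha: “A flat plateau that shifts with temperature suggests a reversible equilibrium”.

The flask gives 34.5%, 54.8% and 34.5%, and alpha adds 34 points.

    starting material + 2 target → 3 target (k = 36000 M⁻² min⁻¹, Ea = 35.0 kJ mol⁻¹)
    starting material → target (k = 0.0200 min⁻¹, Ea = 78.0 kJ mol⁻¹)
    solid substrate ⇌ starting material, rate k3*(cs3 - [starting material]) while solid is left; crystals form when [starting material] > cs3 (solubility = 3.40 mM, k = 0.110 min⁻¹)
    target ⇌ isomer of the product (K = 1.90, k = 0.230 min⁻¹, Ea = 74.0 kJ mol⁻¹, ΔH = −49.0 kJ mol⁻¹)
    (constants at 5 °C)

The unseen remainder is isomer of the product, and its exchange with target, by this step alone and both ways together, relaxes with a half-life of 1.97 min, far shorter than the asked time. At 15.0 h the flask holds 34.5% target and 65.5% isomer of the product. We carry the split to the neighbouring flask at 30 °C along the same line: that gives a split of 3.19, hence 76.1% target. That neighbouring flask holds 75.1% target and 24.9% isomer of the product.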